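**Strategy.** The route rests on disconnecting the bond between the lactone β-carbon (the ring-fusion CH) and the neighbouring CH–OAc carbon of the 14-membered carbocycle. The exocyclic methylene carbon, that β-carbon and the carbinol carbon form a homoallylic alcohol, the retron of a carbonyl allylation. An intramolecular Nozaki–Hiyama–Kishi allylation of an aldehyde by a tethered 3-(bromomethyl)butenolide therefore closes the macrocycle last. In the same operation it shifts the endocyclic butenolide double bond into the exo-methylene and sets both new stereocentres. The precursor is an open-chain, farnesol-derived β,γ-unsaturated aldehyde ending in a preformed epoxy-butenolide, so the lactone and epoxide rings exist before the macrocycle.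

Key step: step 14

Assumption (remark on the chemistry): (S,S)-ProPhenol/Me2Zn is taken to deliver the alkynylzinc to the Si face of enal 8, giving the 4R carbinol; if the sense of induction is the reverse, the (R,R)-ligand is used and nothing else changes. Cembrane locants (C-1 = ring-fusion CH, C-2 = lactone O–CH, C-3/C-4 = epoxide, C-14 = carbinol) are used only in the names of 19 and 20.

**Step 1**
Reactants: 1 (2E,6E)-farnesyl acetate
Product: 2 (2E,6E,10E)-12-hydroxy-3,7,11-trimethyldodeca-2,6,10-trien-1-yl acetate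
Conditions: SeO2 (0.3 equiv), t-BuOOH (3 equiv), salicylic acid (0.1 equiv), CH2Cl2, rt
Reagents that add atoms: tert-butyl hydroperoxide, CC(C)(C)OO (terminal oxidant; the oxygen is transferred via selenium dioxide, O=[Se]=O)
Why: Sharpless–Umbreit allylic oxidation (ene reaction, then [2,3]-sigmatropic shift) attacks the electron-rich terminal trisubstituted olefin at its (E)-methyl group, the allylic-acetate olefin being deactivated, so the 10E geometry is kept and any over-oxidised enal 3 converges in step 2.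

**Step 2**
Reactants: 2 (2E,6E,10E)-12-hydroxy-3,7,11-trimethyldodeca-2,6,10-trien-1-yl acetate
Product: 3 (2E,6E,10E)-3,7,11-trimethyl-12-oxododeca-2,6,10-trien-1-yl acetate
Conditions: MnO2 (excess), CH2Cl2, rt
Reagents that add atoms: none
Why: MnO2 oxidises only the allylic alcohol, without E/Z isomerisation, to the conjugated aldehyde needed for one-carbon homologation.

**Step 3**
Reactants: 3 (2E,6E,10E)-3,7,11-trimethyl-12-oxododeca-2,6,10-trien-1-yl acetate
Product: 4 (2E,6E,10E)-3,7,11-trimethyltrideca-2,6,10,12-tetraen-1-yl acetate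
Conditions: Ph3PCH3Br, KOt-Bu, THF, 0 °C; then 3, –78 → 0 °C
Reagents that add atoms: methyltriphenylphosphonium bromide, C[P+](c1ccccc1)(c1ccccc1)c1ccccc1.[Br-]
Why: Wittig methylenation of the enal with the non-stabilised ylide at low temperature is much faster than attack on the acetate and should give the terminal 1,3-diene with the trisubstituted olefin untouched.

**Step 4**
Reactants: 4 (2E,6E,10E)-3,7,11-trimethyltrideca-2,6,10,12-tetraen-1-yl acetate
Product: 6 (2E,6E,10E)-3,7,11-trimethyltrideca-2,6,10-triene-1,13-diol, via B-alkyl-9-BBN adduct 5 (not isolated)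
Conditions: 9-BBN (1.2 equiv), THF, 0 °C → rt; then EtOH, 3 M NaOH, 30% H2O2, 0 → 40 °C
Reagents that add atoms: hydrogen peroxide, OO; 9-borabicyclo[3.3.1]nonane, [H]B1C2CCCC1CCC2 (boron appears in intermediate 5 only)
Why: 9-BBN hydroborates only the monosubstituted terminus of the diene (anti-Markovnikov, trisubstituted olefins inert), and alkaline peroxide oxidation of 5 should deliver the homoallylic primary alcohol while saponifying the acetate in the same work-up.

**Step 5**
Reactants: 6 (2E,6E,10E)-3,7,11-trimethyltrideca-2,6,10-triene-1,13-diol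
Product: 7 (2E,6E,10E)-13-hydroxy-3,7,11-trimethyltrideca-2,6,10-trienal
Conditions: MnO2 (excess), CH2Cl2, rt
Reagents that add atoms: none
Why: MnO2 is chemoselective for the allylic over the homoallylic primary alcohol and should give the (2E)-enal.

**Step 6**
Reactants: 7 (2E,6E,10E)-13-hydroxy-3,7,11-trimethyltrideca-2,6,10-trienal
Product: 8 (2E,6E,10E)-13-[(tert-butyldimethylsilyl)oxy]-3,7,11-trimethyltrideca-2,6,10-trienal
Conditions: TBSCl, imidazole, CH2Cl2, 0 °C → rt
Reagents that add atoms: tert-butyldimethylsilyl chloride, CC(C)(C)[Si](C)(C)Cl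
Why: Standard silylation of the remaining primary alcohol, needed so that it cannot direct vanadium epoxidation of the neighbouring olefin in step 9.

**Step 7**
Reactants: 8 (2E,6E,10E)-13-[(tert-butyldimethylsilyl)oxy]-3,7,11-trimethyltrideca-2,6,10-trienal; 9 tert-butyldimethyl(prop-2-yn-1-yloxy)silane
Product: 10 (4R,5E,9E,13E)-1,16-bis[(tert-butyldimethylsilyl)oxy]-6,10,14-trimethylhexadeca-5,9,13-trien-2-yn-4-ol
Conditions: 9 (3 equiv), Me2Zn (3 equiv), (S,S)-ProPhenol (20 mol%), Ph3P=O (40 mol%), toluene, 0–4 °C; aq. NH4Cl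
Reagents that add atoms: tert-butyldimethyl(prop-2-yn-1-yloxy)silane (9), C#CCO[Si](C)(C)C(C)(C)C
Why: Dinuclear zinc–ProPhenol-catalysed asymmetric alkynylation of an α,β-unsaturated aldehyde, in which the chiral bimetallic pocket delivers the alkynylzinc to the Si face and so sets the future lactone O–CH centre (4R here, S after the CIP change in 13) by catalyst control.

**Step 8**
Reactants: 10 (4R,5E,9E,13E)-1,16-bis[(tert-butyldimethylsilyl)oxy]-6,10,14-trimethylhexadeca-5,9,13-trien-2-yn-4-ol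
Product: 12 (2Z,4R,5E,9E,13E)-1,16-bis[(tert-butyldimethylsilyl)oxy]-2-iodo-6,10,14-trimethylhexadeca-2,5,9,13-tetraen-4-ol, via sodium alkenylalanate 11 (not isolated)
Conditions: Red-Al (1.6 equiv), THF, 0 °C → rt; EtOAc; then I2, THF, –78 °C; Rochelle salt work-up
Reagents that add atoms: iodine, II; Red-Al, [Na+].COCCO[AlH2-]OCCOC (aluminium appears in intermediate 11 only)
Why: Hydroxyl-directed trans-hydroalumination of the propargylic alcohol places hydride on the proximal and aluminium on the distal alkyne carbon (five-membered alkoxyalanate 11), and iodinolysis with retention should give the (Z)-γ-iodo allylic alcohol with the geometry required for lactonisation.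

**Step 9**
Reactants: 12 (2Z,4R,5E,9E,13E)-1,16-bis[(tert-butyldimethylsilyl)oxy]-2-iodo-6,10,14-trimethylhexadeca-2,5,9,13-tetraen-4-ol
Product: 13 (1S,2Z)-4-[(tert-butyldimethylsilyl)oxy]-1-{(2R,3R)-3-[(3E,7E)-10-[(tert-butyldimethylsilyl)oxy]-4,8-dimethyldeca-3,7-dien-1-yl]-3-methyloxiran-2-yl}-3-iodobut-2-en-1-ol
Conditions: VO(acac)2 (5 mol%), t-BuOOH (1.5 equiv, decane), CH2Cl2, 0 °C → rt
Reagents that add atoms: tert-butyl hydroperoxide, CC(C)(C)OO
Why: Vanadium-catalysed hydroxyl-directed epoxidation touches only the electron-rich allylic trisubstituted olefin (vinyl iodide deactivated, remote olefins undirected), and minimising A(1,3) strain with the cis-methyl group puts the carbinol hydrogen in the olefin plane so that oxygen is delivered syn to OH, which should give the threo epoxy alcohol with both epoxide centres fixed stereospecifically by the E-olefin.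

**Step 10**
Reactants: 13 (1S,2Z)-4-[(tert-butyldimethylsilyl)oxy]-1-{(2R,3R)-3-[(3E,7E)-10-[(tert-butyldimethylsilyl)oxy]-4,8-dimethyldeca-3,7-dien-1-yl]-3-methyloxiran-2-yl}-3-iodobut-2-en-1-ol
Product: 14 (5S)-3-{[(tert-butyldimethylsilyl)oxy]methyl}-5-{(2R,3R)-3-[(3E,7E)-10-[(tert-butyldimethylsilyl)oxy]-4,8-dimethyldeca-3,7-dien-1-yl]-3-methyloxiran-2-yl}furan-2(5H)-one
Conditions: PdCl2(PPh3)2 (5 mol%), CO (1 atm), i-Pr2NEt (1.5 equiv), THF, rt
Reagents that add atoms: carbon monoxide, [C-]#[O+]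
Why: Palladium-catalysed cyclocarbonylation, in which oxidative addition into the (Z)-vinyl iodide, CO insertion and intramolecular alkoxide capture of the acylpalladium close the butenolide without touching the carbinol configuration or the non-allylic epoxide.

**Step 11**
Reactants: 14 (5S)-3-{[(tert-butyldimethylsilyl)oxy]methyl}-5-{(2R,3R)-3-[(3E,7E)-10-[(tert-butyldimethylsilyl)oxy]-4,8-dimethyldeca-3,7-dien-1-yl]-3-methyloxiran-2-yl}furan-2(5H)-one
Product: 15 (5S)-5-{(2R,3R)-3-[(3E,7E)-10-hydroxy-4,8-dimethyldeca-3,7-dien-1-yl]-3-methyloxiran-2-yl}-3-(hydroxymethyl)furan-2(5H)-one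
Conditions: HF·pyridine, pyridine, THF, 0 °C → rt
Reagents that add atoms: none
Why: Buffered HF·pyridine cleaves both primary silyl ethers under conditions too weakly acidic to open the trisubstituted epoxide and too weakly basic to deprotonate the butenolide γ-position.

**Step 12**
Reactants: 15 (5S)-5-{(2R,3R)-3-[(3E,7E)-10-hydroxy-4,8-dimethyldeca-3,7-dien-1-yl]-3-methyloxiran-2-yl}-3-(hydroxymethyl)furan-2(5H)-one
Product: 16 (5S)-3-(bromomethyl)-5-{(2R,3R)-3-[(3E,7E)-10-hydroxy-4,8-dimethyldeca-3,7-dien-1-yl]-3-methyloxiran-2-yl}furan-2(5H)-one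
Conditions: NBS (1.5 equiv), Me2S (1.8 equiv), CH2Cl2, –30 → 0 °C
Reagents that add atoms: N-bromosuccinimide, O=C1CCC(=O)N1Br
Why: Corey–Kim halogenation activates alcohols as alkoxysulfonium salts, but only the allylic one (a 2-(hydroxymethyl)enoate) is displaced by bromide, whereas the homoallylic alkoxysulfonium salt should revert to the alcohol on work-up.

**Step 13**
Reactants: 16 (5S)-3-(bromomethyl)-5-{(2R,3R)-3-[(3E,7E)-10-hydroxy-4,8-dimethyldeca-3,7-dien-1-yl]-3-methyloxiran-2-yl}furan-2(5H)-one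
Product: 17 (3E,7E)-10-{(2R,3R)-3-[(2S)-4-(bromomethyl)-5-oxo-2,5-dihydrofuran-2-yl]-2-methyloxiran-2-yl}-3,7-dimethyldeca-3,7-dienal
Conditions: Dess–Martin periodinane (1.3 equiv), NaHCO3, CH2Cl2, 0 °C; used without chromatography
Reagents that add atoms: none
Why: Buffered Dess–Martin oxidation is neutral enough to give the β,γ-unsaturated aldehyde without migration of the double bond into conjugation and leaves the allylic bromide, epoxide and butenolide intact.

**Step 14**
Reactants: 17 (3E,7E)-10-{(2R,3R)-3-[(2S)-4-(bromomethyl)-5-oxo-2,5-dihydrofuran-2-yl]-2-methyloxiran-2-yl}-3,7-dimethyldeca-3,7-dienal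
Product: 19 (1R,2S,3R,4R,7E,11E,14S)-3,4-epoxy-14-hydroxycembra-7,11,15(17)-trien-16,2-olide, via allylchromium(III) species 18 (not isolated)
Conditions: CrCl2 (10 equiv), 4 Å MS, THF, rt, slow addition of 17 by syringe pump to about 1 mM; aqueous work-up
Reagents that add atoms: chromium(II) chloride, Cl[Cr]Cl (its atoms appear only in intermediate 18; none remain in 19)
Why: Cr(II) reduces the allylic C–Br bond in two one-electron steps to the σ-allylchromium(III) species 18, which adds to the tethered aldehyde through a closed six-membered chair transition state with allylic transposition (SE2′), so the new bond forms at the butenolide β-carbon and the endocyclic double bond becomes the exocyclic methylene. The closest known reaction types are the Nozaki–Hiyama–Kishi allylative macrocyclisation and the Cr-, Zn- or In-mediated Barbier addition of 3-(bromomethyl)furan-2(5H)-one to aldehydes, which gives β-(hydroxyalkyl)-α-methylene-γ-butyrolactones. Only the 14-membered carbocycle is closed, by 14-exo-trig attack of the allyl terminus on the aldehyde carbon; the lactone and the epoxide are already present. The ring-fusion centre C-1 is controlled by the adjacent lactone O–CH centre, the allyl unit being attacked on the face anti to its epoxide-bearing substituent, which should give the trans-disposed lactone. The carbinol centre C-14 is controlled by the chair transition state: the ring locks the allyl geometry as E-type (γ-substituent trans to CH2Cr) and the aldehyde chain sits pseudo-equatorial, which leads to the required anti relationship between the OH and the C-1–C-2 bond. The step needs γ- over α-attack (six-membered transition state), ring closure over oligomerisation (slow addition, high dilution) and tolerance of epoxide, lactone and the enolisable aldehyde, which the weakly basic organochromium(III) reagent, unreactive towards esters and epoxides, provides.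

**Step 15**
Reactants: 19 (1R,2S,3R,4R,7E,11E,14S)-3,4-epoxy-14-hydroxycembra-7,11,15(17)-trien-16,2-olide
Product: 20 (1R,2S,3R,4R,7E,11E,14S)-14-acetoxy-3,4-epoxycembra-7,11,15(17)-trien-16,2-olide (target)
Conditions: Ac2O, pyridine, DMAP (cat.), CH2Cl2, 0 °C
Reagents that add atoms: acetic anhydride, CC(=O)OC(C)=O
Why: DMAP-catalysed acetylation of the secondary alcohol under mild conditions should complete the target without epimerisation or lasting conjugate addition to the methylene lactone.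

**Compound list**

1 | (2E,6E)-3,7,11-trimethyldodeca-2,6,10-trien-1-yl acetate ((E,E)-farnesyl acetate) | CC(C)=CCC/C(C)=C/CC/C(C)=C/COC(C)=O | starting material
2 | (2E,6E,10E)-12-hydroxy-3,7,11-trimethyldodeca-2,6,10-trien-1-yl acetate | OC/C(C)=C/CC/C(C)=C/CC/C(C)=C/COC(C)=O | intermediate
3 | (2E,6E,10E)-3,7,11-trimethyl-12-oxododeca-2,6,10-trien-1-yl acetate | O=C/C(C)=C/CC/C(C)=C/CC/C(C)=C/COC(C)=O | intermediate
4 | (2E,6E,10E)-3,7,11-trimethyltrideca-2,6,10,12-tetraen-1-yl acetate | C=C/C(C)=C/CC/C(C)=C/CC/C(C)=C/COC(C)=O | intermediate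
5 | (2E,6E,10E)-13-(9-borabicyclo[3.3.1]nonan-9-yl)-3,7,11-trimethyltrideca-2,6,10-trien-1-yl acetate (not isolated) | CC(=O)OC/C=C(\C)CC/C=C(\C)CC/C=C(\C)CCB1C2CCCC1CCC2 | intermediate
6 | (2E,6E,10E)-3,7,11-trimethyltrideca-2,6,10-triene-1,13-diol | OCC/C(C)=C/CC/C(C)=C/CC/C(C)=C/CO | intermediate
7 | (2E,6E,10E)-13-hydroxy-3,7,11-trimethyltrideca-2,6,10-trienal | OCC/C(C)=C/CC/C(C)=C/CC/C(C)=C/C=O | intermediate
8 | (2E,6E,10E)-13-[(tert-butyldimethylsilyl)oxy]-3,7,11-trimethyltrideca-2,6,10-trienal | CC(C)(C)[Si](C)(C)OCC/C(C)=C/CC/C(C)=C/CC/C(C)=C/C=O | intermediate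
9 | tert-butyldimethyl(prop-2-yn-1-yloxy)silane | C#CCO[Si](C)(C)C(C)(C)C | starting material
10 | (4R,5E,9E,13E)-1,16-bis[(tert-butyldimethylsilyl)oxy]-6,10,14-trimethylhexadeca-5,9,13-trien-2-yn-4-ol | CC(C)(C)[Si](C)(C)OCC/C(C)=C/CC/C(C)=C/CC/C(C)=C/[C@@H](O)C#CCO[Si](C)(C)C(C)(C)C | intermediate
11 | sodium alkenylalanate (cyclic 2,5-dihydro-1,2-oxaluminol-2-uide with two 2-methoxyethoxy ligands on Al; not isolated) | [Na+].COCCO[Al-]1(OCCOC)O[C@H](/C=C(\C)CC/C=C(\C)CC/C=C(\C)CCO[Si](C)(C)C(C)(C)C)C=C1CO[Si](C)(C)C(C)(C)C | intermediate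
12 | (2Z,4R,5E,9E,13E)-1,16-bis[(tert-butyldimethylsilyl)oxy]-2-iodo-6,10,14-trimethylhexadeca-2,5,9,13-tetraen-4-ol | CC(C)(C)[Si](C)(C)OCC/C(C)=C/CC/C(C)=C/CC/C(C)=C/[C@@H](O)/C=C(\I)CO[Si](C)(C)C(C)(C)C | intermediate
13 | (1S,2Z)-4-[(tert-butyldimethylsilyl)oxy]-1-{(2R,3R)-3-[(3E,7E)-10-[(tert-butyldimethylsilyl)oxy]-4,8-dimethyldeca-3,7-dien-1-yl]-3-methyloxiran-2-yl}-3-iodobut-2-en-1-ol | CC(C)(C)[Si](C)(C)OCC/C(C)=C/CC/C(C)=C/CC[C@@]1(C)O[C@@H]1[C@@H](O)/C=C(\I)CO[Si](C)(C)C(C)(C)C | intermediate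
14 | (5S)-3-{[(tert-butyldimethylsilyl)oxy]methyl}-5-{(2R,3R)-3-[(3E,7E)-10-[(tert-butyldimethylsilyl)oxy]-4,8-dimethyldeca-3,7-dien-1-yl]-3-methyloxiran-2-yl}furan-2(5H)-one | CC(C)(C)[Si](C)(C)OCC/C(C)=C/CC/C(C)=C/CC[C@@]1(C)O[C@@H]1[C@H]2OC(=O)C(CO[Si](C)(C)C(C)(C)C)=C2 | intermediate
15 | (5S)-5-{(2R,3R)-3-[(3E,7E)-10-hydroxy-4,8-dimethyldeca-3,7-dien-1-yl]-3-methyloxiran-2-yl}-3-(hydroxymethyl)furan-2(5H)-one | OCC/C(C)=C/CC/C(C)=C/CC[C@@]1(C)O[C@@H]1[C@H]2OC(=O)C(CO)=C2 | intermediate
16 | (5S)-3-(bromomethyl)-5-{(2R,3R)-3-[(3E,7E)-10-hydroxy-4,8-dimethyldeca-3,7-dien-1-yl]-3-methyloxiran-2-yl}furan-2(5H)-one | OCC/C(C)=C/CC/C(C)=C/CC[C@@]1(C)O[C@@H]1[C@H]2OC(=O)C(CBr)=C2 | intermediate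
17 | (3E,7E)-10-{(2R,3R)-3-[(2S)-4-(bromomethyl)-5-oxo-2,5-dihydrofuran-2-yl]-2-methyloxiran-2-yl}-3,7-dimethyldeca-3,7-dienal | O=CC/C(C)=C/CC/C(C)=C/CC[C@@]1(C)O[C@@H]1[C@H]2OC(=O)C(CBr)=C2 | intermediate
18 | allylchromium(III) dichloride derived from 17 (CH2CrCl2 in place of CH2Br; not isolated) | O=CC/C(C)=C/CC/C(C)=C/CC[C@@]1(C)O[C@@H]1[C@H]2OC(=O)C(C[Cr](Cl)Cl)=C2 | intermediate
19 | (1R,2S,3R,4R,7E,11E,14S)-3,4-epoxy-14-hydroxycembra-7,11,15(17)-trien-16,2-olide (14-membered ring, trans-disposed α-methylene-γ-lactone on C-1/C-2) | C=C1C(=O)O[C@H]2[C@H]1[C@@H](O)C/C(C)=C/CC/C(C)=C/CC[C@@]1(C)O[C@H]21 | intermediate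
20 | (1R,2S,3R,4R,7E,11E,14S)-14-acetoxy-3,4-epoxycembra-7,11,15(17)-trien-16,2-olide | C=C1C(=O)O[C@H]2[C@H]1[C@@H](OC(C)=O)C/C(C)=C/CC/C(C)=C/CC[C@@]1(C)O[C@H]21 | target

**Total step count:** 15 steps. **Longest linear sequence:** 15 steps (from 1; 9 is a purchased reagent).

**Three steps most likely to fail**

Step 14 (key macrocyclisation). What may go wrong: intermolecular coupling outpacing ring closure; protonation or β-elimination of the allylchromium (reductive opening of the lactone) before it meets the aldehyde; translactonisation of the chromium alkoxide; erosion of facial selectivity under macrocyclic strain. The fallback replaces the reductively generated allylmetal by a preformed, isolable allylboronate. It sets out from 16 and returns at 19. Bromide 16 would be borylated with bis(pinacolato)diboron and catalytic Pd2(dba)3 in toluene at 50 °C to give (5S)-5-{(2R,3R)-3-[(3E,7E)-10-hydroxy-4,8-dimethyldeca-3,7-dien-1-yl]-3-methyloxiran-2-yl}-3-[(4,4,5,5-tetramethyl-1,3,2-dioxaborolan-2-yl)methyl]furan-2(5H)-one F1. Buffered Dess–Martin oxidation would then give the corresponding aldehyde, (3E,7E)-3,7-dimethyl-10-{(2R,3R)-2-methyl-3-[(2S)-5-oxo-4-[(4,4,5,5-tetramethyl-1,3,2-dioxaborolan-2-yl)methyl]-2,5-dihydrofuran-2-yl]oxiran-2-yl}deca-3,7-dienal F2. Heating F2 in toluene at 80 °C at high dilution should effect a thermal intramolecular allylboration through the same closed chair transition state (same trans/anti sense, no low-valent metal, borate instead of a nucleophilic metal alkoxide). Aqueous pH 7 work-up would release 19.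

Step 9 (directed epoxidation). What may go wrong: insufficient threo/erythro facial selectivity, oxidation of the bis-allylic alcohol to the dienone, or epoxidation of a remote olefin. The fallback sets the epoxide by reagent control and corrects the carbinol afterwards. It sets out from 8 and returns at 13. Step 7 run with (R,R)-ProPhenol would give (4S,5E,9E,13E)-1,16-bis[(tert-butyldimethylsilyl)oxy]-6,10,14-trimethylhexadeca-5,9,13-trien-2-yn-4-ol F3. Red-Al/I2 as in step 8 would give (2Z,4S,5E,9E,13E)-1,16-bis[(tert-butyldimethylsilyl)oxy]-2-iodo-6,10,14-trimethylhexadeca-2,5,9,13-tetraen-4-ol F4. Sharpless epoxidation (Ti(Oi-Pr)4, D-(–)-diisopropyl tartrate, t-BuOOH, 4 Å MS, CH2Cl2, –20 °C; matched, erythro-selective) should give the erythro epoxy alcohol (1R,2Z)-4-[(tert-butyldimethylsilyl)oxy]-1-{(2R,3R)-3-[(3E,7E)-10-[(tert-butyldimethylsilyl)oxy]-4,8-dimethyldeca-3,7-dien-1-yl]-3-methyloxiran-2-yl}-3-iodobut-2-en-1-ol F5. Mitsunobu inversion (4-nitrobenzoic acid, PPh3, DIAD, toluene, 0 °C) would give the (1S)-4-nitrobenzoate of 13 F6. Methanolysis (K2CO3, MeOH, 0 °C) would give 13.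

Step 7 (asymmetric alkynylation). What may go wrong: low conversion or low enantioselectivity with the β,β-disubstituted enal, or the opposite sense of induction. The fallback separates C–C bond formation from stereocentre formation. It sets out from 8 and returns at 10. The lithium acetylide of 9 (n-BuLi, THF, –78 °C) would add to 8 to give racemic (5E,9E,13E)-1,16-bis[(tert-butyldimethylsilyl)oxy]-6,10,14-trimethylhexadeca-5,9,13-trien-2-yn-4-ol F7. Dess–Martin oxidation would give (5E,9E,13E)-1,16-bis[(tert-butyldimethylsilyl)oxy]-6,10,14-trimethylhexadeca-5,9,13-trien-2-yn-4-one F8. Oxazaborolidine-catalysed reduction ((R)-Me-CBS, catecholborane, toluene, –78 °C, the alkynyl group assumed to act as the small substituent) should give 10.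

**Further compounds**

F1 | step 14 | (5S)-5-{(2R,3R)-3-[(3E,7E)-10-hydroxy-4,8-dimethyldeca-3,7-dien-1-yl]-3-methyloxiran-2-yl}-3-[(4,4,5,5-tetramethyl-1,3,2-dioxaborolan-2-yl)methyl]furan-2(5H)-one | OCC/C(C)=C/CC/C(C)=C/CC[C@@]1(C)O[C@@H]1[C@H]2OC(=O)C(CB3OC(C)(C)C(C)(C)O3)=C2
F2 | step 14 | (3E,7E)-3,7-dimethyl-10-{(2R,3R)-2-methyl-3-[(2S)-5-oxo-4-[(4,4,5,5-tetramethyl-1,3,2-dioxaborolan-2-yl)methyl]-2,5-dihydrofuran-2-yl]oxiran-2-yl}deca-3,7-dienal | O=CC/C(C)=C/CC/C(C)=C/CC[C@@]1(C)O[C@@H]1[C@H]2OC(=O)C(CB3OC(C)(C)C(C)(C)O3)=C2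
F3 | step 9 | (4S,5E,9E,13E)-1,16-bis[(tert-butyldimethylsilyl)oxy]-6,10,14-trimethylhexadeca-5,9,13-trien-2-yn-4-ol | CC(C)(C)[Si](C)(C)OCC/C(C)=C/CC/C(C)=C/CC/C(C)=C/[C@H](O)C#CCO[Si](C)(C)C(C)(C)C
F4 | step 9 | (2Z,4S,5E,9E,13E)-1,16-bis[(tert-butyldimethylsilyl)oxy]-2-iodo-6,10,14-trimethylhexadeca-2,5,9,13-tetraen-4-ol | CC(C)(C)[Si](C)(C)OCC/C(C)=C/CC/C(C)=C/CC/C(C)=C/[C@H](O)/C=C(\I)CO[Si](C)(C)C(C)(C)C
F5 | step 9 | (1R,2Z)-4-[(tert-butyldimethylsilyl)oxy]-1-{(2R,3R)-3-[(3E,7E)-10-[(tert-butyldimethylsilyl)oxy]-4,8-dimethyldeca-3,7-dien-1-yl]-3-methyloxiran-2-yl}-3-iodobut-2-en-1-ol | CC(C)(C)[Si](C)(C)OCC/C(C)=C/CC/C(C)=C/CC[C@@]1(C)O[C@@H]1[C@H](O)/C=C(\I)CO[Si](C)(C)C(C)(C)C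
F6 | step 9 | (1S,2Z)-4-[(tert-butyldimethylsilyl)oxy]-1-{(2R,3R)-3-[(3E,7E)-10-[(tert-butyldimethylsilyl)oxy]-4,8-dimethyldeca-3,7-dien-1-yl]-3-methyloxiran-2-yl}-3-iodobut-2-en-1-yl 4-nitrobenzoate | CC(C)(C)[Si](C)(C)OCC/C(C)=C/CC/C(C)=C/CC[C@@]1(C)O[C@@H]1[C@@H](OC(=O)c3ccc(cc3)[N+](=O)[O-])/C=C(\I)CO[Si](C)(C)C(C)(C)C
F7 | step 7 | racemic (5E,9E,13E)-1,16-bis[(tert-butyldimethylsilyl)oxy]-6,10,14-trimethylhexadeca-5,9,13-trien-2-yn-4-ol | CC(C)(C)[Si](C)(C)OCC/C(C)=C/CC/C(C)=C/CC/C(C)=C/C(O)C#CCO[Si](C)(C)C(C)(C)C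
F8 | step 7 | (5E,9E,13E)-1,16-bis[(tert-butyldimethylsilyl)oxy]-6,10,14-trimethylhexadeca-5,9,13-trien-2-yn-4-one | CC(C)(C)[Si](C)(C)OCC/C(C)=C/CC/C(C)=C/CC/C(C)=C/C(=O)C#CCO[Si](C)(C)C(C)(C)C
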